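## Retrosynthetic overview

1. The target comes from a catalyst-controlled epoxidation of the ring A trisubstituted alkene of a triene bromohydrin (last step).
2. The triene comes from a Lewis-acid allyl–allyl coupling of a ring B allylsilane with a ring A allylic acetate; this joins the CH2 linker to ring A trans to isopropenyl.
3. The ring B allylsilane comes from a bridged bromolactone, and that from a syn-bromohydrin ester. The key step makes this ester: a bromonium-triggered 1,2-shift of methyl from boron to carbon in a cyclohexenyl boronate complex, followed by C–B oxidation.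
4. Ring B is formed first, by an enantioselective Diels–Alder reaction of 2-boryl-butadiene (from chloroprene) with methyl acrylate.
5. Ring A is formed in parallel, by an enantioselective Diels–Alder reaction of a prenal-derived acetoxy diene with methyl vinyl ketone, then methylenation.

Assumption: the sense of induction quoted for each chiral catalyst follows the published model for the parent substrates; if a first run shows the opposite sense, the antipodal catalyst is used with no other change.

## Route

Step 1
Reactants: 1 2-chlorobuta-1,3-diene (chloroprene)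
Product: 3 2-(buta-1,3-dien-2-yl)-4,4,5,5-tetramethyl-1,3,2-dioxaborolane, via dienyl Grignard reagent 2 (not isolated)
Conditions: Mg, ZnCl2 (cat.), BrCH2CH2Br (cat.), THF, reflux; then iPrOBpin, −78 °C → rt
Reagents that add atoms: 2-isopropoxy-4,4,5,5-tetramethyl-1,3,2-dioxaborolane (CC(C)OB1OC(C)(C)C(C)(C)O1)
Why: Grignard formation from the vinylic chloride and electrophilic borylation with an alkoxyboronic ester is the established entry to 2-boryl-1,3-dienes; no stereocenter is formed.

Step 2
Reactants: 3 2-(buta-1,3-dien-2-yl)-4,4,5,5-tetramethyl-1,3,2-dioxaborolane; 4 methyl acrylate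
Product: 5 methyl (1S)-4-(4,4,5,5-tetramethyl-1,3,2-dioxaborolan-2-yl)cyclohex-3-ene-1-carboxylate
Conditions: (R)-diphenylprolinol-derived B-(o-tolyl)oxazaborolidine (20 mol %), Tf2NH (20 mol %), CH2Cl2, −20 °C
Reagents that add atoms: none
Why: Proposed new method: enantioselective Diels–Alder reaction of a 2-boryl diene under chiral oxazaborolidinium catalysis — the cationic boron Lewis acid binds the acrylate carbonyl and shields one α-face while the Bpin group, like methyl or silyloxy, directs the "para" orientation, so C1 is set as S in the sense established for butadiene, isoprene and 2-silyloxybutadiene with acrylates, which together with the thermal cycloadditions of 2-boryl dienes are the closest known reactions.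

Step 3
Reactants: 5 methyl (1S)-4-(4,4,5,5-tetramethyl-1,3,2-dioxaborolan-2-yl)cyclohex-3-ene-1-carboxylate
Product: 8 methyl (1S,3R,4S)-3-bromo-4-hydroxy-4-methylcyclohexane-1-carboxylate, via lithium methylboronate complex 6 (not isolated), via bromo boronic ester 7 (not isolated)
Conditions: MeLi (1.0 equiv), THF, −100 °C; NBS, −100 → −78 °C; then NaBO3·4H2O, THF/H2O, 0 °C → rt
Reagents that add atoms: methyllithium ([Li]C); N-bromosuccinimide (O=C1CCC(=O)N1Br); sodium perborate ([Na+].[O-]OB=O)
Why: Proposed new method: bromonium-triggered 1,2-metallate shift with oxidative interception — MeLi adds to boron faster than to the ester at −100 °C, Br+ from NBS attacks the electron-rich alkenyl β-carbon axially on the face opposite the equatorial ester (sets C3), methyl migrates from boron to the adjacent carbon anti to bromine (new C–CH3 bond, Br and Me trans-diaxial, B and Br cis), the cis B/Br pair in the ring cannot undergo the anti boron–halide elimination that completes a Zweifel olefination, and stereoretentive C–B oxidation then sets C4 and gives the syn-bromohydrin; the closest known reactions are the Zweifel olefination and electrophile-induced 1,2-migrations of alkenyl boronate complexes (selenium or carbon electrophiles) in which the boronic ester is retained.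

Step 4
Reactants: 8 methyl (1S,3R,4S)-3-bromo-4-hydroxy-4-methylcyclohexane-1-carboxylate
Product: 10 (1S,4R,6R)-6-bromo-1-methyl-2-oxabicyclo[2.2.2]octan-3-one, via cis hydroxy ester 9 (not isolated)
Conditions: KOtBu (0.3 equiv), 5 Å MS, THF, 0 °C → rt
Reagents that add atoms: none
Why: Base-catalysed epimerization–lactonization (intramolecular transesterification): the ester α-carbon equilibrates through its enolate and only epimer 9, with CO2Me cis to the tertiary OH, can close to the bridged lactone, so C1 is inverted under thermodynamic control to the configuration of the target, while the cis-disposed Br and alkoxide cannot form an epoxide.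

Step 5
Reactants: 10 (1S,4R,6R)-6-bromo-1-methyl-2-oxabicyclo[2.2.2]octan-3-one
Product: 12 (1S,2R,4R)-2-bromo-1-methyl-4-[3-(trimethylsilyl)prop-1-en-2-yl]cyclohexan-1-ol, via bis(silylmethyl) carbinol 11 (not isolated)
Conditions: TMSCH2MgCl (5 equiv), CeCl3, THF, −78 °C → rt; then SiO2, CH2Cl2
Reagents that add atoms: (trimethylsilyl)methylmagnesium chloride (C[Si](C)(C)C[Mg]Cl)
Why: Bunnelle–Narayanan allylsilane synthesis: the non-basic organocerium reagent adds twice to the lactone carbonyl and Peterson elimination of one Me3Si/OH pair on silica gives the 2-substituted allylsilane, with no stereocenter touched.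

Step 6
Reactants: 13 3-methylbut-2-enal (prenal)
Product: 14 (1E)-3-methylbuta-1,3-dien-1-yl acetate
Conditions: isopropenyl acetate, TsOH (cat.), Cu(OAc)2 (cat.), 95 °C, acetone distilled off
Reagents that add atoms: isopropenyl acetate (CC(=C)OC(C)=O)
Why: Acid-catalysed enol acetylation by acyl transfer from isopropenyl acetate traps the dienol of prenal as the 1-acetoxy diene (mainly E; the Z isomer does not cycloadd); no stereocenter.

Step 7
Reactants: 14 (1E)-3-methylbuta-1,3-dien-1-yl acetate; 15 but-3-en-2-one (methyl vinyl ketone)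
Product: 16 (1R,6S)-6-acetyl-3-methylcyclohex-2-en-1-yl acetate
Conditions: (R)-diphenylprolinol-derived B-(o-tolyl)oxazaborolidine (20 mol %), Tf2NH (20 mol %), CH2Cl2, −78 °C
Reagents that add atoms: none
Why: Diels–Alder reaction under chiral oxazaborolidinium catalysis: the acetoxy (ortho) and methyl (para) directing effects reinforce each other, and face-selective attack on the catalyst-bound enone sets the acetyl-bearing carbon as S (endo gives the cis acetate; the acetoxy carbon is ionized in step 9, so any exo isomer converges).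

Step 8
Reactants: 16 (1R,6S)-6-acetyl-3-methylcyclohex-2-en-1-yl acetate
Product: 17 (1R,6R)-3-methyl-6-(prop-1-en-2-yl)cyclohex-2-en-1-yl acetate
Conditions: Cp2Ti(µ-CH2)(µ-Cl)AlMe2 (1.1 equiv), pyridine (cat.), THF/toluene, −40 → 0 °C
Reagents that add atoms: Cp2Ti(µ-CH2)(µ-Cl)AlMe2, the Tebbe methylenation reagent (C[Al-]1(C)C[Ti](C2C=CC=C2)(C2C=CC=C2)[Cl+]1)
Why: Tebbe methylenation: the titanium methylidene olefinates the ketone much faster than the acetate and is non-basic, so the epimerizable α-stereocenter (the future isopropenyl carbon) and the β-acetoxy group survive.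

Step 9
Reactants: 12 (1S,2R,4R)-2-bromo-1-methyl-4-[3-(trimethylsilyl)prop-1-en-2-yl]cyclohexan-1-ol; 17 (1R,6R)-3-methyl-6-(prop-1-en-2-yl)cyclohex-2-en-1-yl acetate
Product: 18 (1S,2R,4R)-2-bromo-1-methyl-4-{3-[(1S,6S)-3-methyl-6-(prop-1-en-2-yl)cyclohex-2-en-1-yl]prop-1-en-2-yl}cyclohexan-1-ol
Conditions: BF3·OEt2 (0.3 equiv), CH2Cl2, −78 → −40 °C
Reagents that add atoms: none
Why: Lewis acid-catalysed allylic substitution (Hosomi–Sakurai-type SE2′ allylation, as in Ferrier C-allylations): BF3 ionizes the acetate to the 1-methyl-4-isopropenylcyclohexenyl cation, which the 2-substituted allylsilane attacks at the secondary terminus anti to the neighbouring isopropenyl group (the regio- and stereochemistry known from cannabidiol-type couplings of this cation), setting the new stereocenter trans and unveiling the exocyclic methylene.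

Step 10
Reactants: 18 (1S,2R,4R)-2-bromo-1-methyl-4-{3-[(1S,6S)-3-methyl-6-(prop-1-en-2-yl)cyclohex-2-en-1-yl]prop-1-en-2-yl}cyclohexan-1-ol
Product: 19 (1S,2R,4R)-2-bromo-1-methyl-4-{3-[(1R,2R,3S,6S)-6-methyl-3-(prop-1-en-2-yl)-7-oxabicyclo[4.1.0]heptan-2-yl]prop-1-en-2-yl}cyclohexan-1-ol (CNP0213097.1)
Conditions: D-fructose-derived Shi ketone (30 mol %), KHSO5 (as 2KHSO5·KHSO4·K2SO4, 1.3 equiv), K2CO3, Bu4NHSO4, MeCN/CH2(OMe)2/aq. Na2B4O7 buffer, 0 °C
Reagents that add atoms: potassium peroxymonosulfate ([K+].[O-]S(=O)(=O)OO)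
Why: Shi asymmetric epoxidation: the chiral dioxirane reacts with the trisubstituted ring alkene far faster than with the two 1,1-disubstituted alkenes and, through the spiro transition state that gives (R,R)-1-phenylcyclohexene oxide, delivers oxygen to the face syn to the side chain and anti to isopropenyl, setting both epoxide carbons as in the target.

## Compound list

1 | 2-chlorobuta-1,3-diene | C=CC(Cl)=C | starting material
2 | (buta-1,3-dien-2-yl)magnesium chloride | C=CC(=C)[Mg]Cl | intermediate
3 | 2-(buta-1,3-dien-2-yl)-4,4,5,5-tetramethyl-1,3,2-dioxaborolane | C=CC(=C)B1OC(C)(C)C(C)(C)O1 | intermediate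
4 | methyl acrylate | C=CC(=O)OC | starting material
5 | methyl (1S)-4-(4,4,5,5-tetramethyl-1,3,2-dioxaborolan-2-yl)cyclohex-3-ene-1-carboxylate | COC(=O)[C@@H]1CC=C(B2OC(C)(C)C(C)(C)O2)CC1 | intermediate
6 | lithium methylboronate complex of 5 | COC(=O)[C@@H]1CC=C([B-]2(C)OC(C)(C)C(C)(C)O2)CC1.[Li+] | intermediate
7 | methyl (1S,3R,4R)-3-bromo-4-methyl-4-(4,4,5,5-tetramethyl-1,3,2-dioxaborolan-2-yl)cyclohexane-1-carboxylate | COC(=O)[C@@H]1C[C@@H](Br)[C@@](C)(B2OC(C)(C)C(C)(C)O2)CC1 | intermediate
8 | methyl (1S,3R,4S)-3-bromo-4-hydroxy-4-methylcyclohexane-1-carboxylate | COC(=O)[C@@H]1C[C@@H](Br)[C@@](C)(O)CC1 | intermediate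
9 | methyl (1R,3R,4S)-3-bromo-4-hydroxy-4-methylcyclohexane-1-carboxylate | COC(=O)[C@H]1C[C@@H](Br)[C@@](C)(O)CC1 | intermediate
10 | (1S,4R,6R)-6-bromo-1-methyl-2-oxabicyclo[2.2.2]octan-3-one | O=C1O[C@@]2(C)CC[C@@H]1C[C@H]2Br | intermediate
11 | (1S,2R,4R)-2-bromo-4-[2-hydroxy-1,3-bis(trimethylsilyl)propan-2-yl]-1-methylcyclohexan-1-ol | C[Si](C)(C)CC(O)(C[Si](C)(C)C)[C@@H]1CC[C@](C)(O)[C@H](Br)C1 | intermediate
12 | (1S,2R,4R)-2-bromo-1-methyl-4-[3-(trimethylsilyl)prop-1-en-2-yl]cyclohexan-1-ol | C=C(C[Si](C)(C)C)[C@@H]1CC[C@](C)(O)[C@H](Br)C1 | intermediate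
13 | 3-methylbut-2-enal | CC(C)=CC=O | starting material
14 | (1E)-3-methylbuta-1,3-dien-1-yl acetate | CC(=O)O/C=C/C(C)=C | intermediate
15 | but-3-en-2-one | CC(=O)C=C | starting material
16 | (1R,6S)-6-acetyl-3-methylcyclohex-2-en-1-yl acetate | CC(=O)O[C@@H]1C=C(C)CC[C@@H]1C(C)=O | intermediate
17 | (1R,6R)-3-methyl-6-(prop-1-en-2-yl)cyclohex-2-en-1-yl acetate | CC(=O)O[C@@H]1C=C(C)CC[C@@H]1C(C)=C | intermediate
18 | (1S,2R,4R)-2-bromo-1-methyl-4-{3-[(1S,6S)-3-methyl-6-(prop-1-en-2-yl)cyclohex-2-en-1-yl]prop-1-en-2-yl}cyclohexan-1-ol | C=C(C[C@@H]1[C@@H](C(=C)C)CCC(C)=C1)[C@@H]1CC[C@](C)(O)[C@H](Br)C1 | intermediate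
19 | (1S,2R,4R)-2-bromo-1-methyl-4-{3-[(1R,2R,3S,6S)-6-methyl-3-(prop-1-en-2-yl)-7-oxabicyclo[4.1.0]heptan-2-yl]prop-1-en-2-yl}cyclohexan-1-ol | C=C(C[C@@H]1[C@@H](C(=C)C)CC[C@]2(C)O[C@H]12)[C@@H]1CC[C@](C)(O)[C@H](Br)C1 | target

## Step count and risks

Total step count: 10 (steps 1–5 ring B fragment, steps 6–8 ring A fragment, step 9 coupling, step 10 epoxidation).
Longest linear sequence: 7 steps (1 → 2 → 3 → 4 → 5 → 9 → 10).

The three steps most likely to fail:

Step 2 (Diels–Alder reaction of the boryl diene). The diene may be too unreactive toward methyl acrylate, or the Bpin oxygens may disturb the catalyst and lower the ee. The fallback uses the documented diene class, sets out from 15 and 4 and comes back at 5. Silylation of 15 (TIPSOTf, Et3N) gives 2-[tri(propan-2-yl)silyloxy]buta-1,3-diene F1. The same oxazaborolidinium-catalysed Diels–Alder reaction with 4 gives methyl (1S)-4-[tri(propan-2-yl)silyloxy]cyclohex-3-ene-1-carboxylate F2. CsF and PhNTf2 convert the silyl enol ether regiospecifically into methyl (1S)-4-{[(trifluoromethyl)sulfonyl]oxy}cyclohex-3-ene-1-carboxylate F3. Miyaura borylation (PdCl2(dppf), B2pin2, KOAc, dioxane, 80 °C) then gives 5.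

Step 3 (the proposed bromonium-triggered 1,2-shift with oxidation). Possible failures are attack of MeLi on the ester, boron–bromide elimination from 7 during oxidation (returning a methylcyclohexene), or poor facial selectivity. The minor diastereomer (bromine cis to the ester) must be removed from 8 by chromatography, because it would lactonize to the enantiomer of 10. The fallback is known chemistry, sets out from 15 and 4 and comes back at 8. The silyl enol ether F2, made from F1 as described above, is brominated with NBS (THF, −78 °C, axial attack) to methyl (1S,3R)-3-bromo-4-oxocyclohexane-1-carboxylate F4. This is treated at once with MeTi(OiPr)3 (or MeMgBr at −78 °C); methyl adds to the ketone, not the ester, anti to the axial C–Br bond (Cornforth/Felkin control, the classical cis-halohydrin outcome) and gives 8.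

Step 4 (base-catalysed epimerization–lactonization). The alkoxide of the bromohydrin may eliminate HBr or rearrange (semipinacol) before the ester epimerizes. The fallback moves the epimerization to the aldehyde oxidation level, where an amine base suffices; it sets out from 8 and comes back at 10. Reduction of 8 with iBu2AlH (CH2Cl2, −78 °C) gives (1S,3R,4S)-3-bromo-4-hydroxy-4-methylcyclohexane-1-carbaldehyde F5. DBU (cat., CH2Cl2, rt) equilibrates it with (1R,3R,4S)-3-bromo-4-hydroxy-4-methylcyclohexane-1-carbaldehyde F6, which is drained from the equilibrium as the lactol (1S,4R,6R)-6-bromo-1-methyl-2-oxabicyclo[2.2.2]octan-3-ol F7. Oxidation of the lactol (Ag2CO3 on Celite, or TEMPO/PhI(OAc)2) gives 10.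

## Further compounds

F1 | step 2 | 2-[tri(propan-2-yl)silyloxy]buta-1,3-diene | C=CC(=C)O[Si](C(C)C)(C(C)C)C(C)C
F2 | step 2 | methyl (1S)-4-[tri(propan-2-yl)silyloxy]cyclohex-3-ene-1-carboxylate | COC(=O)[C@@H]1CC=C(O[Si](C(C)C)(C(C)C)C(C)C)CC1
F3 | step 2 | methyl (1S)-4-{[(trifluoromethyl)sulfonyl]oxy}cyclohex-3-ene-1-carboxylate | COC(=O)[C@@H]1CC=C(OS(=O)(=O)C(F)(F)F)CC1
F4 | step 3 | methyl (1S,3R)-3-bromo-4-oxocyclohexane-1-carboxylate | COC(=O)[C@@H]1C[C@@H](Br)C(=O)CC1
F5 | step 4 | (1S,3R,4S)-3-bromo-4-hydroxy-4-methylcyclohexane-1-carbaldehyde | O=C[C@@H]1C[C@@H](Br)[C@@](C)(O)CC1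
F6 | step 4 | (1R,3R,4S)-3-bromo-4-hydroxy-4-methylcyclohexane-1-carbaldehyde | O=C[C@H]1C[C@@H](Br)[C@@](C)(O)CC1
F7 | step 4 | (1S,4R,6R)-6-bromo-1-methyl-2-oxabicyclo[2.2.2]octan-3-ol | OC1O[C@@]2(C)CC[C@@H]1C[C@H]2Br
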